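**Strategy.** Each oxolane ring (O1, C2 aryl, C3 CH2OH, C4 OH/arylmethyl, C5) is read as a 3-acyltetrahydrofuran: the tertiary C4–OH stands for a C4–CHO group (Baeyer–Villiger, retention). This unveils a Prins–pinacol rearrangement of a 2-aryl-4-alkenyl-1,3-dioxolane, made from an (S)-allylic diol and an aryl aldehyde. In one operation the oxocarbenium carbon C2 is attacked by alkene carbon C3 (ring closure through the C2–C3 bond of the ring that carries the biaryl), then C5 shifts to C4. Alkene geometry and one carbinol centre set C2, C3 and C4. Two such halves, an aryl bromide and an aryl boronate, are joined by Suzuki coupling before oxidation and debenzylation.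

Key step: step 10

Remark: the sense of chirality transfer in the key step is assigned from a chair model with the tin alkoxide axial, which requires the S carbinol centre supplied by D-glyceraldehyde acetonide. That centre keeps its spatial arrangement from 1 to 13 and 20; the descriptor changes (R in 1, S in 2 and 3, R in 4 to 6, S afterwards; Z in 6, E in 10) are changes of CIP priority only.

**Step 1**
Reactants: 1 (4R)-2,2-dimethyl-1,3-dioxolane-4-carbaldehyde
Product: 2 (4S)-4-ethynyl-2,2-dimethyl-1,3-dioxolane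
Conditions: dimethyl (1-diazo-2-oxopropyl)phosphonate, K2CO3, MeOH, 0 °C to rt
Reagents that add atoms: dimethyl (1-diazo-2-oxopropyl)phosphonate, CC(=O)C(=[N+]=[N-])P(=O)(OC)OC
Why: Seyferth–Gilbert homologation with the Ohira–Bestmann reagent should give the terminal alkyne under carbonate conditions mild enough to leave the α-oxygenated stereocentre untouched.

**Step 2**
Reactants: 2 (4S)-4-ethynyl-2,2-dimethyl-1,3-dioxolane
Product: 3 3-[(4S)-2,2-dimethyl-1,3-dioxolan-4-yl]prop-2-yn-1-ol
Conditions: n-BuLi, THF, −78 °C; (CH2O)n, −78 °C to rt; H2O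
Reagents that add atoms: formaldehyde (as paraformaldehyde), C=O
Why: Addition of the lithium acetylide to formaldehyde (hydroxymethylation) should install the carbon that becomes the C3 hydroxymethyl group of both oxolanes.

**Step 3**
Reactants: 3 3-[(4S)-2,2-dimethyl-1,3-dioxolan-4-yl]prop-2-yn-1-ol
Product: 4 (2Z)-3-[(4R)-2,2-dimethyl-1,3-dioxolan-4-yl]-3-iodoprop-2-en-1-ol
Conditions: NaAlH2(OCH2CH2OMe)2, THF, 0 °C; EtOAc; then I2, THF, −78 to 0 °C
Reagents that add atoms: iodine, II
Why: Hydroxyl-directed trans-hydroalumination puts hydride on the alkyne carbon next to CH2OH and aluminium on the distal carbon, and iodinolysis with retention should give the Z iodide with iodine cis to CH2OH; the low temperature is meant to prevent β-elimination of the dioxolane oxygen to an allene.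

**Step 4**
Reactants: 4 (2Z)-3-[(4R)-2,2-dimethyl-1,3-dioxolan-4-yl]-3-iodoprop-2-en-1-ol
Product: 5 (2Z)-3-[(4R)-2,2-dimethyl-1,3-dioxolan-4-yl]-3-iodoprop-2-en-1-yl pivalate
Conditions: PivCl, pyridine, DMAP (cat.), CH2Cl2, 0 °C
Reagents that add atoms: pivaloyl chloride, CC(C)(C)C(Cl)=O
Why: Acylation of the primary allylic alcohol; the pivalate should survive organozinc, Lewis acid and aqueous phosphate and is removed together with the formates in step 17.

**Step 5**
Reactants: 5 (2Z)-3-[(4R)-2,2-dimethyl-1,3-dioxolan-4-yl]-3-iodoprop-2-en-1-yl pivalate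
Product: 6 (2Z,4R)-4,5-dihydroxy-3-iodopent-2-en-1-yl pivalate
Conditions: AcOH–H2O (4:1), 40 °C
Reagents that add atoms: none
Why: Acid-catalysed hydrolysis of the isopropylidene acetal should free the 1,2-diol without touching the vinyl iodide or the pivalate.

**Step 6**
Reactants: 7 (4-benzyloxy-3-methoxyphenyl)methanol
Product: 8 1-benzyloxy-4-(chloromethyl)-2-methoxybenzene
Conditions: SOCl2, CH2Cl2, 0 °C
Reagents that add atoms: thionyl chloride, ClS(Cl)=O
Why: Chlorination of a benzylic alcohol through its chlorosulfite, made easy by the electron-rich ring.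

**Step 7**
Reactants: 8 1-benzyloxy-4-(chloromethyl)-2-methoxybenzene; 6 (2Z,4R)-4,5-dihydroxy-3-iodopent-2-en-1-yl pivalate
Product: 10 (2E,4S)-3-(4-benzyloxy-3-methoxybenzyl)-4,5-dihydroxypent-2-en-1-yl pivalate, via benzylzinc chloride 9 (not isolated)
Conditions: 8, Zn dust, LiCl, THF, 25 °C; then 6, Pd(PPh3)4 (5 mol %), THF, 25 °C
Reagents that add atoms: none
Why: LiCl-assisted zinc insertion into the benzylic chloride followed by Negishi coupling, which retains alkene geometry, should give the E alkene with the arylmethyl group cis to CH2OPiv; benzylic zinc reagents are protonated only slowly by the free diol.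

**Step 8**
Reactants: 11 3-bromo-4-hydroxy-5-methoxybenzaldehyde (5-bromovanillin)
Product: 12 4-benzyloxy-3-bromo-5-methoxybenzaldehyde
Conditions: BnBr, K2CO3, DMF, 25 °C
Reagents that add atoms: benzyl bromide, BrCc1ccccc1
Why: Williamson etherification of the phenol.

**Step 9**
Reactants: 10 (2E,4S)-3-(4-benzyloxy-3-methoxybenzyl)-4,5-dihydroxypent-2-en-1-yl pivalate; 12 4-benzyloxy-3-bromo-5-methoxybenzaldehyde
Product: 13 (2E)-3-(4-benzyloxy-3-methoxybenzyl)-3-[(4S)-2-(4-benzyloxy-3-bromo-5-methoxyphenyl)-1,3-dioxolan-4-yl]prop-2-en-1-yl pivalate (both epimers at the acetal carbon)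
Conditions: PPTS (cat.), MgSO4, benzene, 80 °C
Reagents that add atoms: none
Why: Acid-catalysed acetalisation with removal of water should give the 2-aryl-1,3-dioxolane; the configuration of the acetal carbon does not matter because it is ionised in step 10.

**Step 10**
Reactants: 13 (2E)-3-(4-benzyloxy-3-methoxybenzyl)-3-[(4S)-2-(4-benzyloxy-3-bromo-5-methoxyphenyl)-1,3-dioxolan-4-yl]prop-2-en-1-yl pivalate
Product: 14 [(2S,3R,4S)-2-(4-benzyloxy-3-bromo-5-methoxyphenyl)-4-(4-benzyloxy-3-methoxybenzyl)-4-formyloxolan-3-yl]methyl pivalate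
Conditions: SnCl4 (2 equiv), CH2Cl2, −78 to −30 °C; Et3N, aq NaHCO3
Reagents that add atoms: none
Why: SnCl4 opens the dioxolane at the allylic oxygen to give the (E)-aryl oxocarbenium ion on O1 while tin stays on the carbinol oxygen; alkene carbon C3 then attacks C2 in a chair 6-endo-trig Prins closure (oxane ring, new C2–C3 bond), and the tertiary cation at C4 is quenched by a pinacol 1,2-shift of C5 from the carbinol carbon to C4 (ring contraction to the oxolane), which leaves the old carbinol carbon as the formyl group. The closest known reaction type is the Prins–pinacol rearrangement of 4-alkenyl-1,3-dioxolanes to 3-acyltetrahydrofurans. At C2 the aryl group sits equatorial on the chair; at C3 the E alkene places CH2OPiv equatorial and therefore trans to the aryl group; at C4, C5 arrives on the same alkene face that C2 took at C3, so benzyl stays cis to CH2OPiv and the formyl group ends trans to it. The absolute sense comes from the S carbinol carbon, whose stannyloxy group should take the axial site to avoid A(1,2) strain with the benzyl group on C4, which selects one alkene face. The step needs the productive C–O cleavage (only the O1 oxocarbenium ion can reach the alkene), alkyl shift faster than hydride shift (the carbinol hydrogen is equatorial and out of line with the empty orbital) and no ionisation of the allylic pivalate or of the product's benzylic C2–O1 bond, all helped by the low temperature and the bromine on the aryl ring.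

**Step 11**
Reactants: 12 4-benzyloxy-3-bromo-5-methoxybenzaldehyde
Product: 15 (4-benzyloxy-3-bromo-5-methoxyphenyl)methanol
Conditions: NaBH4, MeOH–THF, 0 °C
Reagents that add atoms: none
Why: Borohydride reduction of the aryl aldehyde, with aryl bromide and benzyl ether inert.

**Step 12**
Reactants: 15 (4-benzyloxy-3-bromo-5-methoxyphenyl)methanol
Product: 16 2-benzyloxy-1-bromo-5-(chloromethyl)-3-methoxybenzene
Conditions: SOCl2, CH2Cl2, 0 °C
Reagents that add atoms: thionyl chloride, ClS(Cl)=O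
Why: Chlorination of the benzylic alcohol as in step 6.

**Step 13**
Reactants: 16 2-benzyloxy-1-bromo-5-(chloromethyl)-3-methoxybenzene; 6 (2Z,4R)-4,5-dihydroxy-3-iodopent-2-en-1-yl pivalate
Product: 18 (2E,4S)-3-(4-benzyloxy-3-bromo-5-methoxybenzyl)-4,5-dihydroxypent-2-en-1-yl pivalate, via bromo-substituted benzylzinc chloride 17 (not isolated)
Conditions: 16, Zn dust, LiCl, THF, 25 °C; then 6, Pd(PPh3)4 (5 mol %), THF, 25 °C
Reagents that add atoms: none
Why: Zinc insertion and Negishi coupling as in step 7; oxidative addition into the vinyl iodide is far faster than into the hindered, electron-rich aryl bromide at 25 °C, so the bromide handle should survive.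

**Step 14**
Reactants: 18 (2E,4S)-3-(4-benzyloxy-3-bromo-5-methoxybenzyl)-4,5-dihydroxypent-2-en-1-yl pivalate; 19 4-benzyloxy-3-methoxybenzaldehyde
Product: 20 (2E)-3-(4-benzyloxy-3-bromo-5-methoxybenzyl)-3-[(4S)-2-(4-benzyloxy-3-methoxyphenyl)-1,3-dioxolan-4-yl]prop-2-en-1-yl pivalate (both epimers at the acetal carbon)
Conditions: PPTS (cat.), MgSO4, benzene, 80 °C
Reagents that add atoms: none
Why: Acid-catalysed acetalisation as in step 9.

**Step 15**
Reactants: 20 (2E)-3-(4-benzyloxy-3-bromo-5-methoxybenzyl)-3-[(4S)-2-(4-benzyloxy-3-methoxyphenyl)-1,3-dioxolan-4-yl]prop-2-en-1-yl pivalate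
Product: 21 [(2S,3R,4S)-2-(4-benzyloxy-3-methoxyphenyl)-4-(4-benzyloxy-3-bromo-5-methoxybenzyl)-4-formyloxolan-3-yl]methyl pivalate
Conditions: SnCl4 (2 equiv), CH2Cl2, −78 to −30 °C; Et3N, aq NaHCO3
Reagents that add atoms: none
Why: Prins–pinacol rearrangement with the same chair control as in step 10 should set the same (2S,3R,4S) array; the bromine here deactivates the benzyl ring against Friedel–Crafts capture of any benzylic cation.

**Step 16**
Reactants: 14 [(2S,3R,4S)-2-(4-benzyloxy-3-bromo-5-methoxyphenyl)-4-(4-benzyloxy-3-methoxybenzyl)-4-formyloxolan-3-yl]methyl pivalate; 21 [(2S,3R,4S)-2-(4-benzyloxy-3-methoxyphenyl)-4-(4-benzyloxy-3-bromo-5-methoxybenzyl)-4-formyloxolan-3-yl]methyl pivalate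
Product: 23 biaryl dialdehyde in which the former C–Br carbon of the 2-aryl ring of 14 is bonded to the former C–Br carbon of the benzyl ring of 21 (both oxolanes 2S,3R,4S; two CHO, two CH2OPiv, four OBn), via pinacol boronate 22 (not isolated)
Conditions: B2pin2, KOAc, Pd2(dba)3, XPhos, 1,4-dioxane, 100 °C; then 21, aq K3PO4, 80 °C
Reagents that add atoms: none
Why: Miyaura borylation of the aryl bromide followed in the same flask by Suzuki–Miyaura coupling should form the di-ortho-alkoxy biaryl with a bulky biarylphosphine ligand; neither aldehyde has an α-hydrogen, so the base is tolerated.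

**Step 17**
Reactants: 23 biaryl dialdehyde
Product: 25 tetra-O-benzyl ether of the target (both oxolanes 2S,3R,4S; two tertiary OH, two CH2OH, four OBn), via bis-formate 24 (not isolated)
Conditions: mCPBA, NaHCO3, CH2Cl2, 0 °C to rt; then NaOMe (cat.), MeOH–THF, 45 °C
Reagents that add atoms: mCPBA, OOC(=O)c1cccc(Cl)c1
Why: Baeyer–Villiger oxidation of the α-quaternary aldehydes, in which the tertiary carbon C4 should migrate in preference to hydride and with retention, puts oxygen where the formyl group was, and base-catalysed methanolysis then removes the two formates and the two pivalates.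

**Step 18**
Reactants: 25 tetra-O-benzyl ether of the target
Product: 26 CNP0269573.1
Conditions: H2 (1 atm), Pd/C, EtOAc–EtOH, 25 °C
Reagents that add atoms: none
Why: Hydrogenolysis of the four aryl benzyl ethers should be much faster than cleavage of the benzylic C2–O1 bonds of the oxolanes under neutral conditions at atmospheric pressure.

**Compound list**
1 | (4R)-2,2-dimethyl-1,3-dioxolane-4-carbaldehyde (D-glyceraldehyde acetonide) | O=C[C@H]1COC(C)(C)O1 | starting material
2 | (4S)-4-ethynyl-2,2-dimethyl-1,3-dioxolane | C#C[C@H]1COC(C)(C)O1 | intermediate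
3 | 3-[(4S)-2,2-dimethyl-1,3-dioxolan-4-yl]prop-2-yn-1-ol | OCC#C[C@H]1COC(C)(C)O1 | intermediate
4 | (2Z)-3-[(4R)-2,2-dimethyl-1,3-dioxolan-4-yl]-3-iodoprop-2-en-1-ol | OC/C=C(\I)[C@H]1COC(C)(C)O1 | intermediate
5 | (2Z)-3-[(4R)-2,2-dimethyl-1,3-dioxolan-4-yl]-3-iodoprop-2-en-1-yl pivalate | CC(C)(C)C(=O)OC/C=C(\I)[C@H]1COC(C)(C)O1 | intermediate
6 | (2Z,4R)-4,5-dihydroxy-3-iodopent-2-en-1-yl pivalate | CC(C)(C)C(=O)OC/C=C(\I)[C@H](O)CO | intermediate
7 | (4-benzyloxy-3-methoxyphenyl)methanol | OCc1ccc(OCc2ccccc2)c(OC)c1 | starting material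
8 | 1-benzyloxy-4-(chloromethyl)-2-methoxybenzene | ClCc1ccc(OCc2ccccc2)c(OC)c1 | intermediate
9 | (4-benzyloxy-3-methoxybenzyl)zinc chloride | Cl[Zn]Cc1ccc(OCc2ccccc2)c(OC)c1 | intermediate (not isolated)
10 | (2E,4S)-3-(4-benzyloxy-3-methoxybenzyl)-4,5-dihydroxypent-2-en-1-yl pivalate | CC(C)(C)C(=O)OC/C=C(\Cc1ccc(OCc2ccccc2)c(OC)c1)[C@H](O)CO | intermediate
11 | 3-bromo-4-hydroxy-5-methoxybenzaldehyde (5-bromovanillin) | O=Cc1cc(OC)c(O)c(Br)c1 | starting material
12 | 4-benzyloxy-3-bromo-5-methoxybenzaldehyde | O=Cc1cc(OC)c(OCc2ccccc2)c(Br)c1 | intermediate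
13 | (2E)-3-(4-benzyloxy-3-methoxybenzyl)-3-[(4S)-2-(4-benzyloxy-3-bromo-5-methoxyphenyl)-1,3-dioxolan-4-yl]prop-2-en-1-yl pivalate, both acetal epimers | CC(C)(C)C(=O)OC/C=C(\Cc1ccc(OCc2ccccc2)c(OC)c1)[C@H]1COC(c2cc(OC)c(OCc3ccccc3)c(Br)c2)O1 | intermediate
14 | [(2S,3R,4S)-2-(4-benzyloxy-3-bromo-5-methoxyphenyl)-4-(4-benzyloxy-3-methoxybenzyl)-4-formyloxolan-3-yl]methyl pivalate | COc1cc(C[C@@]2(C=O)CO[C@H](c3cc(OC)c(OCc4ccccc4)c(Br)c3)[C@H]2COC(=O)C(C)(C)C)ccc1OCc1ccccc1 | intermediate
15 | (4-benzyloxy-3-bromo-5-methoxyphenyl)methanol | OCc1cc(OC)c(OCc2ccccc2)c(Br)c1 | intermediate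
16 | 2-benzyloxy-1-bromo-5-(chloromethyl)-3-methoxybenzene | ClCc1cc(OC)c(OCc2ccccc2)c(Br)c1 | intermediate
17 | (4-benzyloxy-3-bromo-5-methoxybenzyl)zinc chloride | Cl[Zn]Cc1cc(OC)c(OCc2ccccc2)c(Br)c1 | intermediate (not isolated)
18 | (2E,4S)-3-(4-benzyloxy-3-bromo-5-methoxybenzyl)-4,5-dihydroxypent-2-en-1-yl pivalate | CC(C)(C)C(=O)OC/C=C(\Cc1cc(OC)c(OCc2ccccc2)c(Br)c1)[C@H](O)CO | intermediate
19 | 4-benzyloxy-3-methoxybenzaldehyde | O=Cc1ccc(OCc2ccccc2)c(OC)c1 | starting material
20 | (2E)-3-(4-benzyloxy-3-bromo-5-methoxybenzyl)-3-[(4S)-2-(4-benzyloxy-3-methoxyphenyl)-1,3-dioxolan-4-yl]prop-2-en-1-yl pivalate, both acetal epimers | CC(C)(C)C(=O)OC/C=C(\Cc1cc(OC)c(OCc2ccccc2)c(Br)c1)[C@H]1COC(c2ccc(OCc3ccccc3)c(OC)c2)O1 | intermediate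
21 | [(2S,3R,4S)-2-(4-benzyloxy-3-methoxyphenyl)-4-(4-benzyloxy-3-bromo-5-methoxybenzyl)-4-formyloxolan-3-yl]methyl pivalate | COc1cc(C[C@@]2(C=O)CO[C@H](c3ccc(OCc4ccccc4)c(OC)c3)[C@H]2COC(=O)C(C)(C)C)cc(Br)c1OCc1ccccc1 | intermediate
22 | pinacol boronate of 14 (Bpin in place of Br) | COc1cc(C[C@@]2(C=O)CO[C@H](c3cc(OC)c(OCc4ccccc4)c(B4OC(C)(C)C(C)(C)O4)c3)[C@H]2COC(=O)C(C)(C)C)ccc1OCc1ccccc1 | intermediate (not isolated)
23 | biaryl dialdehyde (14 and 21 joined at their former C–Br carbons; both oxolanes 2S,3R,4S) | COc1cc(C[C@@]2(C=O)CO[C@H](c3cc(OC)c(OCc7ccccc7)c(-c4cc(C[C@@]5(C=O)CO[C@H](c6ccc(OCc7ccccc7)c(OC)c6)[C@H]5COC(=O)C(C)(C)C)cc(OC)c4OCc4ccccc4)c3)[C@H]2COC(=O)C(C)(C)C)ccc1OCc1ccccc1 | intermediate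
24 | bis-formate (OCHO in place of each CHO of 23, same configuration) | COc1cc(C[C@@]2(OC=O)CO[C@H](c3cc(OC)c(OCc7ccccc7)c(-c4cc(C[C@@]5(OC=O)CO[C@H](c6ccc(OCc7ccccc7)c(OC)c6)[C@H]5COC(=O)C(C)(C)C)cc(OC)c4OCc4ccccc4)c3)[C@H]2COC(=O)C(C)(C)C)ccc1OCc1ccccc1 | intermediate (not isolated)
25 | tetra-O-benzyl ether of the target (four phenols as OBn; both oxolanes 2S,3R,4S) | COc1cc(C[C@@]2(O)CO[C@H](c3cc(OC)c(OCc7ccccc7)c(-c4cc(C[C@@]5(O)CO[C@H](c6ccc(OCc7ccccc7)c(OC)c6)[C@H]5CO)cc(OC)c4OCc4ccccc4)c3)[C@H]2CO)ccc1OCc1ccccc1 | intermediate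
26 | CNP0269573.1 (both oxolanes 2S,3R,4S) | COc1cc(C[C@@]2(O)CO[C@H](c3cc(OC)c(O)c(-c4cc(C[C@@]5(O)CO[C@H](c6ccc(O)c(OC)c6)[C@H]5CO)cc(OC)c4O)c3)[C@H]2CO)ccc1O | target

**Totals.** Total step count: 18. Longest linear sequence: 11 steps (1, 2, 3, 4, 5, 7, 9, 10, 16, 17, 18).

**Steps most likely to fail**

1. Step 10 (step 15 shares the risk). The product's benzylic C2–O1 bond may re-ionise under SnCl4 and the cation be captured by the electron-rich benzyl ring, the allylic pivalate may ionise, or the preference for one chair may be too small. The fallback sets out from 10 and 12 and comes back at 14. Diol 10 is silylated on both hydroxyls (Et3SiCl, imidazole) to the bis(triethylsilyl) ether F1, and aldehyde 12 is converted with HC(OMe)3 and PPTS into the dimethyl acetal F2. Treating F1 with F2 and catalytic Me3SiOTf in CH2Cl2 at −78 °C should exchange the acetal with the primary silyl ether only, so the same oxocarbenium ion forms regiospecifically under a weak Lewis acid. The Prins closure is then terminated by pinacol shift with loss of the silyl group from the bulky, axially disposed silyloxy carbinol, giving 14.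

2. Step 17. Hydride may migrate instead of C4 in the Criegee intermediates (giving carboxylic acids), or the peracid may oxidise the alkoxy-arenes. The fallback sets out from 23 and comes back at 25. MeMgBr (THF, −78 °C, pivalates untouched) should give the bis(1-hydroxyethyl) compound F3 as a mixture of carbinol epimers, and Dess–Martin periodinane the bis(methyl ketone) F4. Baeyer–Villiger oxidation with CF3CO3H (from (CF3CO)2O and urea–H2O2, Na2HPO4 buffer), in which tertiary alkyl migrates far better than methyl, gives the bis(acetate) F5. NaOMe in MeOH then cleaves acetates and pivalates to 25.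

3. Step 16. The hindered ortho-benzyloxy boronate may protodeboronate faster than it transmetalates, and the two aldehydes may degrade in hot aqueous base. The fallback sets out from 13 and 20 and comes back at 23, bypassing 14, 21 and 22. Dioxolane 13 is borylated (B2pin2, KOAc, PdCl2(dppf), dioxane) to the pinacol boronate F6, which is coupled with dioxolane 20 (Pd(OAc)2, SPhos, K3PO4, toluene–H2O) to the bis(dioxolane) F7, at a stage where no aldehyde is present. SnCl4 at −78 °C then runs the Prins–pinacol rearrangement on both dioxolanes in one operation to give 23.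

**Further compounds**
F1 | step 10 | (2E,4S)-3-(4-benzyloxy-3-methoxybenzyl)-4,5-bis(triethylsilyloxy)pent-2-en-1-yl pivalate | CC(C)(C)C(=O)OC/C=C(\Cc1ccc(OCc2ccccc2)c(OC)c1)[C@H](O[Si](CC)(CC)CC)CO[Si](CC)(CC)CC
F2 | step 10 | 2-benzyloxy-1-bromo-5-(dimethoxymethyl)-3-methoxybenzene | COC(OC)c1cc(OC)c(OCc2ccccc2)c(Br)c1
F3 | step 17 | bis(1-hydroxyethyl) analogue of 23 (CH(OH)CH3 in place of each CHO, carbinol epimers) | COc1cc(C[C@@]2(C(C)O)CO[C@H](c3cc(OC)c(OCc7ccccc7)c(-c4cc(C[C@@]5(C(C)O)CO[C@H](c6ccc(OCc7ccccc7)c(OC)c6)[C@H]5COC(=O)C(C)(C)C)cc(OC)c4OCc4ccccc4)c3)[C@H]2COC(=O)C(C)(C)C)ccc1OCc1ccccc1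
F4 | step 17 | bis(methyl ketone) analogue of 23 (COCH3 in place of each CHO) | COc1cc(C[C@@]2(C(C)=O)CO[C@H](c3cc(OC)c(OCc7ccccc7)c(-c4cc(C[C@@]5(C(C)=O)CO[C@H](c6ccc(OCc7ccccc7)c(OC)c6)[C@H]5COC(=O)C(C)(C)C)cc(OC)c4OCc4ccccc4)c3)[C@H]2COC(=O)C(C)(C)C)ccc1OCc1ccccc1
F5 | step 17 | bis(acetate) (OAc in place of each CHO of 23, same configuration) | COc1cc(C[C@@]2(OC(C)=O)CO[C@H](c3cc(OC)c(OCc7ccccc7)c(-c4cc(C[C@@]5(OC(C)=O)CO[C@H](c6ccc(OCc7ccccc7)c(OC)c6)[C@H]5COC(=O)C(C)(C)C)cc(OC)c4OCc4ccccc4)c3)[C@H]2COC(=O)C(C)(C)C)ccc1OCc1ccccc1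
F6 | step 16 | pinacol boronate of dioxolane 13 (Bpin in place of Br) | CC(C)(C)C(=O)OC/C=C(\Cc1ccc(OCc2ccccc2)c(OC)c1)[C@H]1COC(c2cc(OC)c(OCc3ccccc3)c(B3OC(C)(C)C(C)(C)O3)c2)O1
F7 | step 16 | bis(dioxolane) (13 and 20 joined at their former C–Br carbons) | CC(C)(C)C(=O)OC/C=C(\Cc1ccc(OCc2ccccc2)c(OC)c1)[C@H]1COC(c2cc(OC)c(OCc3ccccc3)c(-c3cc(C/C(=C\COC(=O)C(C)(C)C)[C@H]4COC(c5ccc(OCc6ccccc6)c(OC)c5)O4)cc(OC)c3OCc3ccccc3)c2)O1
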